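## The problem

The target 16 is an achiral, symmetric dimer in which two 7-acetyl-3,6,8-trihydroxy-4,4-dimethylnaphthalen-1(4H)-one halves are joined by one methylene carbon between their C2 atoms. Each half is numbered C1 (ketone), C2 (bridge carbon), C3 (enol carbon), C4 (gem-dimethyl carbon), C4a and C8a (ring fusion) and C5 to C8 (rest of the aromatic ring A, acetyl on C7); ring B is C1 to C4 plus C4a and C8a. The quaternary C4 keeps ring B from aromatizing, so ring B is a cyclic 1,3-dione enol fused to an acylresorcinol. There is no stereocentre, so the difficulty is purely constitutional: ring A is fully substituted except at C5, and its acetyl group sits between two oxygens, a position that direct acylation of a 6,8-dioxygenated naphthalenone would have to win against the open C5. The fragile part is the methylene-bis(1,3-dione): strong acid can dehydrate the two facing enols to a 4H-pyran, hot base can open the bridge by retro-Michael loss, and the electron-rich ring A is sensitive to oxidants. The feature that allows a convergent construction of ring A is the C4a=C8a bond. In a monocyclic ring B precursor it is a tetrasubstituted alkene with a methyl on C4a (the future C5) and an ester on C8a (the future C8), cis to each other and conjugated with the C1 ketone, which makes it a non-aromatic equivalent of an ortho-toluate. Because C2, C4 and C8a carry no hydrogen, that methyl is the only position a strong base can deprotonate.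

## Retrosynthesis

**16 to 15.** The last operation cuts no skeletal bond. Target 16 is led back to its tetramethyl ether 15 by cutting four O–CH3 bonds, two at the C3 enols and two at the C6 phenols. The C6 methoxy groups are what the ring-forming step leaves behind, and the C3 methoxy groups are what keeps ring B inert to base in that step. Carrying free enols and phenols through the annulation would require a polyanion of doubtful solubility. The forward reaction must cleave an aryl methyl ether ortho to an acetyl group and a vinylogous methyl ester without dehydrating the bis(dione).

**15 to 10 and 13 (key disconnection).** In each ring A of 15 the bonds C5–C6 and C7–C8 are cut. This returns the bis(dienone ester) 10, which keeps both rings B and the bridge, and two molecules of the acetylketene acetal 13, which supplies C6 and the acetyl-bearing C7. The neighbouring cuts (C4a–C5 with C8–C8a, C4a–C8a, or C1–C8a) all leave the acetyl group to be added afterwards to a ring with two competing positions. This cut delivers C6–O, the C7 acetyl and the C8 hydroxyl in one event. The precursor has two rings instead of four and eight fewer skeletal carbons. The forward reaction must deprotonate each C4a methyl, add the carbanion to the ketene acetal carbon, close ring A by Dieckmann attack on the ester, and aromatize, twice in one molecule.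

**13 to 11 and 12.** The bond between the vinylic CH and the acetyl carbonyl of 13 is cut, giving 1,1-dimethoxyethene 11 and acetyl chloride 12. C-Acylation of a ketene acetal is the direct route to an acylketene acetal and needs no protecting group.

**10 to 9.** The two C3 O–CH3 bonds are cut, giving the bis(vinylogous acid) 9. Methyl is chosen because it leaves in the same final operation as the C6 methyl ethers. The forward reaction must place the methyl on the C3 oxygen rather than the C1 oxygen.

**9 to 7 and 8.** Both C2–CH2 bonds are cut, giving two molecules of the monocyclic dione 7 and formaldehyde 8. Bridging at the dione stage is preferred over bridging an aromatic precursor, because C2 of 7 is the only nucleophilic carbon, whereas a resorcinol ester offers two activated ring positions. This is the mild formaldehyde coupling typical of cyclic 1,3-diones.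

**7 to 6.** The C4a=C8a double bond is cut in the aldol sense, giving the open-chain triketo ester 6. The alternative is a dearomatizing double C-methylation of an aromatic resorcinol ester. It was set aside because it must alkylate twice at the carbon flanked by only one oxygen, where such phenolates prefer the carbon between the two oxygens or O-alkylation. In 6 the quaternary carbon is present from the start, and ring closure is an intramolecular condensation on a ketone that would be too hindered for an intermolecular one.

**6 to 3 and 4.** The C2–C3 bond (chain C4–C5 of 6) is cut, giving the acid chloride 3 and the bis(silyl enol ether) 4 of methyl acetoacetate. They combine through the silyl enol ether 5. An acid chloride is needed because a hard dianion would attack the ketone of a keto ester instead.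

**3 to 2 to 1.** The acid chloride 3 comes from the acid 2, which comes from the commercial ester 1 by saponification. The gem-dimethyl group is bought, not made.

## Roads not taken

Alternative 1: Both rings A are cut at C4a–C8a. A bis(4-hydroxy-2-pyranone), 1,11-bis(4-hydroxy-2-oxo-2H-pyran-6-yl)-3,3,9,9-tetramethylundecane-2,4,8,10-tetraone A1, would be opened by KOH in methanol to two triketo methyl esters. Each ester-flanked methylene (C8a) would then condense on the C4a ketone, giving the bis(resorcylate) dimethyl 6,6'-(2,8-dimethyl-3,7-dioxononane-2,8-diyl)bis(2,4-dihydroxybenzoate) A2. Rings B would follow by double Claisen closure of C2 onto the C1 esters, and C7 would be acetylated last.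

- Merits: aldol aromatization of a triketo ester is the best precedented arene synthesis of all four plans. Ring B is made last as a free dione, so the enol ether regiochemistry of step 6 never arises. In both respects this road is better than the chosen one.
- Weak points: A1 carries four ketones and two pyranones. After opening, the central C2 methylenes can aldolize onto the C6 ketones in a competing six-membered closure. The two non-enolizable β-diketone units around C4 invite retro-Claisen cleavage in methanolic KOH. The acetyl groups still have to be placed at C7 against C5 and against O-acylation.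
- Comparison: the chosen plan offers a much smaller precursor, a single acidic site in the key step, and an acetyl group that arrives with the ring.

Alternative 2: Both rings B are cut at C1–C8a. The bis(β-keto ester) dimethyl 2,4-bis[2-(3,5-dimethoxyphenyl)-2-methylpropanoyl]pentanedioate A3 would be cyclized with P2O5 in MeSO3H. Each ester carbon acylates the arene ortho to the quaternary carbon, giving 2,2'-methylenebis(3-hydroxy-6,8-dimethoxy-4,4-dimethylnaphthalen-1(4H)-one) A4.

- Merits: the building blocks are simple, the plan is two-directional, there is no cryogenic carbanion chemistry, and the acylation site is unambiguous because the two free ortho positions of each arene are equivalent. On scale and operational ease this road is superior.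
- Weak points: the product is a methylene-bis(1,3-dione) formed in the very dehydrating acid that converts such units into pyrans. β-Keto esters can lose the ester under these conditions. A4 still lacks both acetyl groups, and C7 lies between two methoxy groups with C5 as competitor. Three ethers per half must then be cleaved.
- Comparison: the chosen plan forms the bridge under mild conditions and needs no arene acylation, at the price of an organolithium step.

Alternative 3: Both rings A are cut at C4a–C5 and C8–C8a. Two molecules of 1,1-dimethoxy-3-(trimethylsilyloxy)buta-1,3-diene A6 would add to the bromo enone bonds of 2,2'-methylenebis(6-bromo-3-methoxy-4,4-dimethylcyclohexa-2,5-dien-1-one) A5. Loss of HBr and methanol would give 2,2'-methylenebis(6-hydroxy-3,8-dimethoxy-4,4-dimethylnaphthalen-1(4H)-one) A7.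

- Merits: the conditions are neutral, the regiochemistry of such dienes with α-halo enones is reliable, and A6 is one silylation away from 13. The mildness is a real advantage over a strong-base step.
- Weak points: A5 is not a quinone. It is a cross-conjugated dienone whose β-carbon C4a is next to the quaternary C4, so a double cycloaddition is likely to be slow. A7 lacks the acetyl groups, which must later be placed at C7 against C5. The C8 methyl ether sits where the chelated hydroxyl is wanted.
- Comparison: the chosen plan builds the same ring from the same four-carbon unit but lets C7 attack an ester, so the C8 oxygen and the acetyl group are both correct from the outset.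

Key step: step 8

Remark: 16 has no stereocentre and is drawn as the C1-keto/C3-enol tautomer of ring B; diene 4 is treated as a purchasable reagent (otherwise two successive O-silylations of methyl acetoacetate supply it) with immaterial ketene acetal geometry; equivalents on the Reactants lines are those of the balanced equation, and any excess charged is given under Conditions.

## Route

Step 1
Reactants: 1 methyl 2,2-dimethyl-3-oxobutanoate
Product: 2 2,2-dimethyl-3-oxobutanoic acid
Conditions: KOH (1.1 equiv), H2O/MeOH, 0 → 20 °C; then cold 1 M HCl to pH 2, extraction and concentration without heating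
Reagents that add atoms: potassium hydroxide, [K+].[OH-]
Why: Ester saponification by acyl–oxygen cleavage; dilute cold hydroxide is used so that retro-Claisen cleavage of the non-enolizable β-keto ester stays slow, and the β-keto acid is kept cold to avoid decarboxylation.

Step 2
Reactants: 2 2,2-dimethyl-3-oxobutanoic acid
Product: 3 2,2-dimethyl-3-oxobutanoyl chloride
Conditions: (COCl)2 (1.2 equiv), DMF (cat.), CH2Cl2, 0 → 20 °C; volatiles removed, used crude
Reagents that add atoms: oxalyl chloride, ClC(=O)C(=O)Cl
Why: Acid chloride formation through the Vilsmeier-type chloroiminium catalyst under neutral, cold conditions; the quaternary α-carbon excludes ketene formation and the methyl ketone is not touched by a catalytic amount of DMF.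

Step 3
Reactants: 3 2,2-dimethyl-3-oxobutanoyl chloride; 4 1-methoxy-1,3-bis(trimethylsilyloxy)buta-1,3-diene
Product: 6 methyl 6,6-dimethyl-3,5,7-trioxooctanoate, via silyl enol ether 5 (not isolated)
Conditions: CH2Cl2, −78 → 20 °C, 14 h; then 1 M HCl (aq), 20 °C
Reagents that add atoms: none
Why: Uncatalysed C-acylation of a 1,3-bis(silyl enol ether) at its terminal carbon, a vinylogous Mukaiyama-type acylation that is the standard route to 3,5-dioxo esters. The acid chloride carbonyl is far more electrophilic than the neopentyl-type ketone of 3, and aqueous acid removes the remaining silyl group from 5.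

Step 4
Reactants: 6 methyl 6,6-dimethyl-3,5,7-trioxooctanoate
Product: 7 methyl 4-hydroxy-2,3,3-trimethyl-6-oxocyclohexa-1,4-diene-1-carboxylate
Conditions: K2CO3 (2 equiv), MeOH, 0 → 20 °C; then 1 M HCl (aq)
Reagents that add atoms: none
Why: Intramolecular Knoevenagel-type aldol condensation of a 3,5,7-triketo ester: the ester-flanked methylene (future C8a) adds to the C7 ketone (future C4a) in a six-membered closure helped by the gem-dimethyl group, and dehydration gives the alkylidene β-keto ester. The quaternary carbon blocks aromatization, so the product stops at the vinylogous acid, and the enolate of the 3,5-dione protects the chain against retro-Claisen cleavage.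

Step 5
Reactants: 7 methyl 4-hydroxy-2,3,3-trimethyl-6-oxocyclohexa-1,4-diene-1-carboxylate (two equivalents); 8 formaldehyde
Product: 9 dimethyl 5,5'-methylenebis(4-hydroxy-2,3,3-trimethyl-6-oxocyclohexa-1,4-diene-1-carboxylate)
Conditions: 37% aq. CH2O (0.5 equiv), piperidine (cat.), EtOH, 20 °C
Reagents that add atoms: none
Why: Tandem Knoevenagel condensation and Michael addition at the only acidic C–H of the cyclic 1,3-dione, the classical formaldehyde coupling of such diones (as with dimedone). With half an equivalent of aldehyde at ambient temperature it should stop at the methylene-bis compound without dehydration to a pyran.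

Step 6
Reactants: 9 dimethyl 5,5'-methylenebis(4-hydroxy-2,3,3-trimethyl-6-oxocyclohexa-1,4-diene-1-carboxylate)
Product: 10 dimethyl 5,5'-methylenebis(4-methoxy-2,3,3-trimethyl-6-oxocyclohexa-1,4-diene-1-carboxylate)
Conditions: Me3SiCHN2 (3 equiv), toluene/MeOH 4:1, 0 → 20 °C
Reagents that add atoms: trimethylsilyldiazomethane, C[Si](C)(C)C=[N+]=[N-]
Why: O-Methylation of a vinylogous acid by a diazoalkane (proton transfer, then methyl transfer in the ion pair), run without acid or base so that neither pyran formation nor bridge cleavage can start. The methyl is expected on the C3 oxygen because the cross-conjugated C1-keto enol is the preferred tautomer, and because a methoxy group on the C1 oxygen would lie in the ring plane between the C8a ester and the bridge CH2, whereas the C4 methyl groups stand above and below that plane.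

Step 7
Reactants: 11 1,1-dimethoxyethene (two equivalents); 12 acetyl chloride
Product: 13 4,4-dimethoxybut-3-en-2-one
Conditions: Et2O, 0 → 20 °C; distillation under reduced pressure
Reagents that add atoms: none
Why: C-Acylation of a ketene acetal by an acid chloride; the second equivalent of 11 takes up the HCl and ends as methyl acetate and chloromethane, which avoids an amine base that would turn acetyl chloride into ketene.

Step 8
Reactants: 10 dimethyl 5,5'-methylenebis(4-methoxy-2,3,3-trimethyl-6-oxocyclohexa-1,4-diene-1-carboxylate); 13 4,4-dimethoxybut-3-en-2-one (two equivalents)
Product: 15 2,2'-methylenebis(7-acetyl-8-hydroxy-3,6-dimethoxy-4,4-dimethylnaphthalen-1(4H)-one), via dilithium bis(dienolate) 14 (not isolated)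
Conditions: LiN(iPr)2 (2.2 equiv), THF, −78 °C; then 13 (3 equiv), −78 → 20 °C; 1 M HCl (aq)
Reagents that add atoms: none
Why: LiN(iPr)2 removes a proton from each C4a methyl, the only acidic C–H of 10 (C2, C4 and C8a are fully substituted and the bridge CH2 is not conjugated with a carbonyl), to give the bis(dienolate) 14, stabilized by the C8 ester and the C1 ketone. Each dienolate reacts through its methylene terminus C5, because attack through C8a would only build a quaternary centre reversibly, and adds in Michael fashion to the ketene acetal carbon C6 of one molecule of 13. The acetyl-stabilized enolate so formed attacks the neighbouring ester carbonyl C8 through C7, a 6-exo-trig Dieckmann closure of ring A that expels methoxide; the methoxide then removes the C7 and C5 protons in turn, one methoxy group leaves C6, and ring A aromatizes to the phenolate. The closest known reaction type is the Staunton–Weinreb annulation of ortho-toluate anions with β-alkoxy enones (Michael addition, Dieckmann condensation, elimination), here applied to a vinylogous toluate in which the C1 dienone takes the place of the arene. Both rings A close in the same 6-exo-trig mode and independently, since the two reacting sites are insulated by the C2–CH2–C2' bridge. No stereocentre is formed. The step needs γ- over α-attack of the dienolate, 1,4- over 1,2-addition to 13 and C-acylation at C7; these are secured by the blocked C8a, by the vinylogous carbonate character of the acetyl carbonyl of 13, and by the six-membered transition state, and the irreversible aromatization draws the preceding equilibria forward. The ring B enol ethers should survive because C3 is shielded by the gem-dimethyl group and the amide base is consumed at −78 °C before warming.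

Step 9
Reactants: 15 2,2'-methylenebis(7-acetyl-8-hydroxy-3,6-dimethoxy-4,4-dimethylnaphthalen-1(4H)-one)
Product: 16 2,2'-methylenebis(7-acetyl-3,6,8-trihydroxy-4,4-dimethylnaphthalen-1(4H)-one)
Conditions: BBr3 (8 equiv), CH2Cl2, −78 → 0 °C; then H2O, 0 °C
Reagents that add atoms: none
Why: Lewis-acid ether cleavage: the C6 methyl ethers are activated by chelation of boron between the ether oxygen and the ortho acetyl carbonyl, and the C3 vinylogous esters are cleaved through boron enolates that hydrolyse on work-up. Aryl ketones and chelated phenols tolerate BBr3, and the low temperature with a cold aqueous quench is chosen to keep the two ring B enols from dehydrating to a pyran.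

## Compound list

1 | methyl 2,2-dimethyl-3-oxobutanoate | COC(=O)C(C)(C)C(C)=O | starting material
2 | 2,2-dimethyl-3-oxobutanoic acid | CC(=O)C(C)(C)C(=O)O | intermediate
3 | 2,2-dimethyl-3-oxobutanoyl chloride | CC(=O)C(C)(C)C(=O)Cl | intermediate
4 | 1-methoxy-1,3-bis(trimethylsilyloxy)buta-1,3-diene (mixture of ketene acetal geometries, immaterial) | COC(O[Si](C)(C)C)=CC(=C)O[Si](C)(C)C | starting material
5 | methyl (2Z)-6,6-dimethyl-5,7-dioxo-3-(trimethylsilyloxy)oct-2-enoate (silyl group mobile, geometry of no consequence) | COC(=O)/C=C(\O[Si](C)(C)C)CC(=O)C(C)(C)C(C)=O | intermediate (not isolated)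
6 | methyl 6,6-dimethyl-3,5,7-trioxooctanoate | COC(=O)CC(=O)CC(=O)C(C)(C)C(C)=O | intermediate
7 | methyl 4-hydroxy-2,3,3-trimethyl-6-oxocyclohexa-1,4-diene-1-carboxylate | COC(=O)C1=C(C)C(C)(C)C(O)=CC1=O | intermediate
8 | formaldehyde | C=O | starting material
9 | dimethyl 5,5'-methylenebis(4-hydroxy-2,3,3-trimethyl-6-oxocyclohexa-1,4-diene-1-carboxylate) | COC(=O)C1=C(C)C(C)(C)C(O)=C(CC2=C(O)C(C)(C)C(C)=C(C(=O)OC)C2=O)C1=O | intermediate
10 | dimethyl 5,5'-methylenebis(4-methoxy-2,3,3-trimethyl-6-oxocyclohexa-1,4-diene-1-carboxylate) | COC(=O)C1=C(C)C(C)(C)C(OC)=C(CC2=C(OC)C(C)(C)C(C)=C(C(=O)OC)C2=O)C1=O | intermediate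
11 | 1,1-dimethoxyethene | C=C(OC)OC | starting material
12 | acetyl chloride | CC(=O)Cl | starting material
13 | 4,4-dimethoxybut-3-en-2-one | COC(OC)=CC(C)=O | intermediate
14 | dilithium bis(dienolate) of 10 (each C4a methyl deprotonated; drawn as the C1 O-enolate with an exocyclic C4a=CH2) | [Li+].[Li+].COC(=O)C1=C([O-])C(CC2=C(OC)C(C)(C)C(=C)C(C(=O)OC)=C2[O-])=C(OC)C(C)(C)C1=C | intermediate (not isolated)
15 | 2,2'-methylenebis(7-acetyl-8-hydroxy-3,6-dimethoxy-4,4-dimethylnaphthalen-1(4H)-one) | CC(=O)c1c(OC)cc2c(c1O)C(=O)C(CC1=C(OC)C(C)(C)c3cc(OC)c(C(C)=O)c(O)c3C1=O)=C(OC)C2(C)C | intermediate
16 | 2,2'-methylenebis(7-acetyl-3,6,8-trihydroxy-4,4-dimethylnaphthalen-1(4H)-one) | CC(=O)c1c(O)cc2c(c1O)C(=O)C(CC1=C(O)C(C)(C)c3cc(O)c(C(C)=O)c(O)c3C1=O)=C(O)C2(C)C | target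

## Step count and least certain steps

Total step count: 9. Longest linear sequence: 8 steps (steps 1 to 6, then 8 and 9); step 7 is a one-step side branch.

**Step 8 (key step).** The most likely failure is a conjugate addition that is too slow. The β-carbon of 13 carries two donor oxygens and 14 is a strongly stabilized, hindered nucleophile, so proton transfer from the acetyl methyl of 13, or simple return of 10 on work-up, may outrun C–C bond formation. Reaction of only one of the two halves is the second possibility. The fallback replaces the Michael addition by an acylation and sets out from 10. The bis(dienolate) 14 is treated with diketene, which acetoacetylates each C5 carbanion and should give dimethyl 5,5'-methylenebis[2-(2,4-dioxopentyl)-4-methoxy-3,3-dimethyl-6-oxocyclohexa-1,4-diene-1-carboxylate] F1. NaOMe in methanol then closes each ring A by Claisen attack of the diketone carbon C7 on the C8 ester, with spontaneous enolization to the arene. The product, 2,2'-methylenebis(7-acetyl-6,8-dihydroxy-3-methoxy-4,4-dimethylnaphthalen-1(4H)-one) F2, already has free C6 hydroxyls. Cleavage of its two enol ethers under the conditions of step 9 brings the material back to the route at 16.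

**Step 6.** The risk is poor site selectivity between the C1 and C3 oxygens of each ring, and, less likely, cycloaddition of the diazoalkane to the electron-poor C4a=C8a bond. The fallback makes the site of methylation irrelevant, since the C1 and C3 oxygens of ring B become one tautomeric pair once the methyl groups are removed. It sets out from 9, which is methylated without regard to site, or steered to the C1 oxygens with Me2SO4 and K2CO3 in acetone. The fully isomeric ether is dimethyl 5,5'-methylenebis(6-methoxy-2,3,3-trimethyl-4-oxocyclohexa-1,5-diene-1-carboxylate) F3, which still has the C4a methyl as its only acidic site. Annulation with 13 as in step 8 should give 3,3'-methylenebis(6-acetyl-5-hydroxy-4,7-dimethoxy-1,1-dimethylnaphthalen-2(1H)-one) F4. BBr3 as in step 9 converts F4, and any mixed isomer, into 16, where the fallback rejoins the route.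

**Step 4.** The risk is that the triketo ester cyclizes through oxygen (lactonization to a 4-hydroxy-2-pyranone or hemiketal formation), that the acetyl methyl condenses on the C3 ketone in the other possible six-membered aldol closure, or that the acetyl group is lost by retro-Claisen cleavage before the hindered C7 ketone is attacked by the ester-flanked carbon. The fallback changes both the nucleophile and the mode of activation. It sets out from 3 and 4, omits the aqueous acid of step 3 so that the silyl enol ether 5 is kept, and treats 5 in the same flask with TiCl4 in CH2Cl2 (−78 → 20 °C). An intramolecular Mukaiyama aldol addition of the silyl enol ether carbon to the Lewis-acid-activated ketone, followed by elimination, should give 7 directly, where the route is rejoined. This fallback makes no compound outside the list (entry F0).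

**Step 9.** The risk is that the strong Lewis acid promotes dehydrative closure of a pyran between the two ring B enols, or that the four ethers are cleaved at different rates and partly methylated material remains. The fallback separates the two kinds of ether and avoids boron halides. It sets out from 15. Dilute aqueous HCl in THF hydrolyses the two vinylogous esters to 2,2'-methylenebis(7-acetyl-3,8-dihydroxy-6-methoxy-4,4-dimethylnaphthalen-1(4H)-one) F5. NaSEt in DMF then removes the two aryl methyl groups by nucleophilic attack at methyl, helped by the ortho acetyl group, and gives 16.

## Further compounds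

F1 | step 8 | dimethyl 5,5'-methylenebis[2-(2,4-dioxopentyl)-4-methoxy-3,3-dimethyl-6-oxocyclohexa-1,4-diene-1-carboxylate] | COC(=O)C1=C(CC(=O)CC(C)=O)C(C)(C)C(OC)=C(CC2=C(OC)C(C)(C)C(CC(=O)CC(C)=O)=C(C(=O)OC)C2=O)C1=O
F2 | step 8 | 2,2'-methylenebis(7-acetyl-6,8-dihydroxy-3-methoxy-4,4-dimethylnaphthalen-1(4H)-one) | CC(=O)c1c(O)cc2c(c1O)C(=O)C(CC1=C(OC)C(C)(C)c3cc(O)c(C(C)=O)c(O)c3C1=O)=C(OC)C2(C)C
F3 | step 6 | dimethyl 5,5'-methylenebis(6-methoxy-2,3,3-trimethyl-4-oxocyclohexa-1,5-diene-1-carboxylate) | COC(=O)C1=C(C)C(C)(C)C(=O)C(CC2=C(OC)C(C(=O)OC)=C(C)C(C)(C)C2=O)=C1OC
F4 | step 6 | 3,3'-methylenebis(6-acetyl-5-hydroxy-4,7-dimethoxy-1,1-dimethylnaphthalen-2(1H)-one) | CC(=O)c1c(OC)cc2c(c1O)C(OC)=C(CC1=C(OC)c3c(O)c(C(C)=O)c(OC)cc3C(C)(C)C1=O)C(=O)C2(C)C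
F0 | step 4 | none | none
F5 | step 9 | 2,2'-methylenebis(7-acetyl-3,8-dihydroxy-6-methoxy-4,4-dimethylnaphthalen-1(4H)-one) | CC(=O)c1c(OC)cc2c(c1O)C(=O)C(CC1=C(O)C(C)(C)c3cc(OC)c(C(C)=O)c(O)c3C1=O)=C(O)C2(C)C
A1 | alternative 1 | 1,11-bis(4-hydroxy-2-oxo-2H-pyran-6-yl)-3,3,9,9-tetramethylundecane-2,4,8,10-tetraone | O=C1C=C(O)C=C(CC(=O)C(C)(C)C(=O)CCCC(=O)C(C)(C)C(=O)CC2=CC(O)=CC(=O)O2)O1
A2 | alternative 1 | dimethyl 6,6'-(2,8-dimethyl-3,7-dioxononane-2,8-diyl)bis(2,4-dihydroxybenzoate) | COC(=O)c1c(O)cc(O)cc1C(C)(C)C(=O)CCCC(=O)C(C)(C)c1cc(O)cc(O)c1C(=O)OC
A3 | alternative 2 | dimethyl 2,4-bis[2-(3,5-dimethoxyphenyl)-2-methylpropanoyl]pentanedioate (mixture of stereoisomers, both centres lost on cyclization) | COC(=O)C(CC(C(=O)OC)C(=O)C(C)(C)c1cc(OC)cc(OC)c1)C(=O)C(C)(C)c1cc(OC)cc(OC)c1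
A4 | alternative 2 | 2,2'-methylenebis(3-hydroxy-6,8-dimethoxy-4,4-dimethylnaphthalen-1(4H)-one) | COc1cc(OC)c2c(c1)C(C)(C)C(O)=C(CC1=C(O)C(C)(C)c3cc(OC)cc(OC)c3C1=O)C2=O
A5 | alternative 3 | 2,2'-methylenebis(6-bromo-3-methoxy-4,4-dimethylcyclohexa-2,5-dien-1-one) | COC1=C(CC2=C(OC)C(C)(C)C=C(Br)C2=O)C(=O)C(Br)=CC1(C)C
A6 | alternative 3 | 1,1-dimethoxy-3-(trimethylsilyloxy)buta-1,3-diene | COC(OC)=CC(=C)O[Si](C)(C)C
A7 | alternative 3 | 2,2'-methylenebis(6-hydroxy-3,8-dimethoxy-4,4-dimethylnaphthalen-1(4H)-one) | COc1cc(O)cc2c1C(=O)C(CC1=C(OC)C(C)(C)c3cc(O)cc(OC)c3C1=O)=C(OC)C2(C)C
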